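**Retrosynthetic overview**

1. Germacrane locants are used: C1 hemiketal carbon, C4 methyl-bearing ether carbon, C5=C6 exocyclic enol-lactone bond, C6–O/C12=O lactone, C7=C11, C8 acyloxy carbon, C10 methyl-bearing CH, C13 acetoxymethyl.
2. Enabling feature: the oxolane C4–O bond together with the C5=C6 bond is the allylic (SN2′) isomer of a C4=C5 olefin beside a C6 lactol, and the ylidene-butenolide ring (O, C6, C7, C11, C12) is a furan at a lower oxidation level. C4–C5 can therefore be made as the C4=C5 bond of a plain 2-alkenylfuran while C1 stays a free ketone.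
3. Disconnections (backwards): desilylation; acid isomerization of a γ-hydroxybutenolide (C6–OH) to the C4–O–C1 hemiketal and the C5=C6 ylidene; singlet-oxygen oxidation of the furan; ring-closing metathesis at C4=C5 of an acyclic vinylfuran/isopropenyl diene.
4. The diene comes from a Weinreb amide and a 3-methylbut-3-enyl Grignard reagent (C1–C2), an asymmetric transfer hydrogenation (C8), a zinc-homoenolate acylation (C8–C9, C10 from the bromo ester) and a directed metalation/vinylation of a 3-furoic acid (C5–C6).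
5. Ring order: furan (purchased) → temporary γ-lactone (steps 5–6) → ten-membered carbocycle (step 11) → butenolide (step 14) → oxolane and nine-membered oxacycle (step 15).

Key step: step 11

Remark (assumption): compounds 1, 7, 13, 16 and 17 are taken as commercially available; TBS = tert-butyldimethylsilyl, TBDPS = tert-butyldiphenylsilyl.

**Route**

Step 1
Reactants: 1 furan-3,4-diyldimethanol
Product: 2 [4-(TBSOCH2)furan-3-yl]methanol
Conditions: NaH (1.0 equiv), THF, 0 °C; TBSCl (1.0 equiv), 0 °C → rt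
Reagents that add atoms: tert-butyl(chloro)dimethylsilane (TBSCl), CC(C)(C)[Si](C)(C)Cl
Why: Monosilylation of a symmetric diol through its monosodium alkoxide (O-silylation); the two hydroxymethyl groups are equivalent, so only mono versus bis protection has to be controlled.

Step 2
Reactants: 2 [4-(TBSOCH2)furan-3-yl]methanol
Product: 3 4-(TBSOCH2)furan-3-carboxylic acid
Conditions: TEMPO (cat.), PhI(OAc)2 (2.2 equiv), MeCN/H2O, rt
Reagents that add atoms: water, O
Why: Oxoammonium-catalysed oxidation of the primary alcohol to the aldehyde and, through its hydrate, to the acid; chlorite, which would attack the furan, is avoided.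

Step 3
Reactants: 3 4-(TBSOCH2)furan-3-carboxylic acid
Product: 6 2-ethenyl-4-(TBSOCH2)furan-3-carboxylic acid, via dilithiated furoate 4 (not isolated), via furylzinc chloride 5 (not isolated)
Conditions: LDA (2.2 equiv), THF, −78 °C; ZnCl2, −78 → 0 °C; bromoethene, Pd(PPh3)4 (5 mol %), rt; dilute HCl work-up
Reagents that add atoms: bromoethene, C=CBr
Why: The carboxylate directs ortho-lithiation to the adjacent furan α-position (the future C6) rather than the remote α-position, and transmetalation to zinc allows a Negishi coupling that installs C5 as a vinyl group.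

Step 4
Reactants: 6 2-ethenyl-4-(TBSOCH2)furan-3-carboxylic acid; 7 methyl (2S)-3-bromo-2-methylpropanoate
Product: 10 methyl (2R)-4-[2-ethenyl-4-(TBSOCH2)furan-3-yl]-2-methyl-4-oxobutanoate, via acid chloride 8 (not isolated), via alkylzinc bromide 9 (not isolated)
Conditions: 7, Zn dust, LiCl, THF, 40 °C; 6, 1-chloro-N,N,2-trimethylprop-1-en-1-amine, CH2Cl2, 0 °C; combine, Pd(PPh3)4 (5 mol %), THF, 0 °C → rt
Reagents that add atoms: none
Why: Negishi-type acylation of a β-zincio ester (zinc homoenolate) by the acid chloride, made under neutral conditions, forms C8–C9; the C10 stereocentre comes unchanged from 7 because it is neither metalated nor enolized.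

Step 5
Reactants: 10 methyl (2R)-4-[2-ethenyl-4-(TBSOCH2)furan-3-yl]-2-methyl-4-oxobutanoate
Product: 11 (3R,5S)-5-[2-ethenyl-4-(TBSOCH2)furan-3-yl]-3-methyloxolan-2-one
Conditions: RuCl[(S,S)-TsDPEN](p-cymene) (1 mol %), HCO2H/Et3N (5:2), DMF, 40 °C; then PPTS (cat.), PhMe, 50 °C
Reagents that add atoms: none
Why: Noyori-type asymmetric transfer hydrogenation of the heteroaryl ketone, in which the (S,S) catalyst should deliver hydride to give the (S)-carbinol at C8 (catalyst control), followed by lactonization to the trans-lactone, which also allows removal of any cis isomer.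

Step 6
Reactants: 11 (3R,5S)-5-[2-ethenyl-4-(TBSOCH2)furan-3-yl]-3-methyloxolan-2-one
Product: 12 (2R,4S)-4-[2-ethenyl-4-(TBSOCH2)furan-3-yl]-4-hydroxy-N-methoxy-N,2-dimethylbutanamide
Conditions: MeNH(OMe)·HCl, i-PrMgCl, THF, −20 °C
Reagents that add atoms: N,O-dimethylhydroxylamine hydrochloride, CNOC.Cl
Why: Aminolysis of the lactone by the chloromagnesium amide (Weinreb amide formation) opens the temporary ring without touching C8 or C10.

Step 7
Reactants: 12 (2R,4S)-4-[2-ethenyl-4-(TBSOCH2)furan-3-yl]-4-hydroxy-N-methoxy-N,2-dimethylbutanamide; 13 4-bromo-2-methylbut-1-ene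
Product: 15 (6R,8S)-8-[2-ethenyl-4-(TBSOCH2)furan-3-yl]-8-hydroxy-2,6-dimethyloct-1-en-5-one, via Grignard reagent 14 (not isolated)
Conditions: 13, Mg, THF, rt; then 12, THF, −78 → 0 °C (3 equiv of 14); aq. NH4Cl
Reagents that add atoms: none
Why: Grignard addition to the Weinreb amide stops at the C1 ketone through the chelated tetrahedral intermediate; the first equivalent of 14 is consumed by the free hydroxyl group.

Step 8
Reactants: 16 2-(TBDPSO)acetaldehyde; 17 ethyl 2-(triphenyl-λ5-phosphanylidene)propanoate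
Product: 18 ethyl (2E)-4-(TBDPSO)-2-methylbut-2-enoate
Conditions: CH2Cl2, rt
Reagents that add atoms: none
Why: Wittig olefination with a stabilized ylide, which should give the (E)-trisubstituted enoate of the side chain.

Step 9
Reactants: 18 ethyl (2E)-4-(TBDPSO)-2-methylbut-2-enoate
Product: 19 (2E)-4-(TBDPSO)-2-methylbut-2-enoic acid
Conditions: LiOH·H2O, THF/MeOH/H2O, rt; then 1 M HCl to pH 4
Reagents that add atoms: lithium hydroxide, [Li+].[OH-]
Why: Saponification of the ethyl ester; the TBDPS ether and the olefin geometry are stable to these conditions.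

Step 10
Reactants: 15 (6R,8S)-8-[2-ethenyl-4-(TBSOCH2)furan-3-yl]-8-hydroxy-2,6-dimethyloct-1-en-5-one; 19 (2E)-4-(TBDPSO)-2-methylbut-2-enoic acid
Product: 20 (1S,3R)-1-[2-ethenyl-4-(TBSOCH2)furan-3-yl]-3,7-dimethyl-4-oxooct-7-en-1-yl (2E)-4-(TBDPSO)-2-methylbut-2-enoate
Conditions: DIC, DMAP, CH2Cl2, 0 °C → rt
Reagents that add atoms: none
Why: Steglich esterification of the C8 carbinol, which proceeds with retention because the C8–O bond is not broken.

Step 11
Reactants: 20 (1S,3R)-1-[2-ethenyl-4-(TBSOCH2)furan-3-yl]-3,7-dimethyl-4-oxooct-7-en-1-yl (2E)-4-(TBDPSO)-2-methylbut-2-enoate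
Product: 21 (4S,6R,10Z)-3-(TBSOCH2)-6,10-dimethyl-7-oxo-4,5,6,7,8,9-hexahydrocyclodeca[b]furan-4-yl (2E)-4-(TBDPSO)-2-methylbut-2-enoate
Conditions: second-generation Hoveyda–Grubbs catalyst, RuCl2(H2IMes)(=CH–C6H4-2-OiPr) (10 mol %), 1,4-benzoquinone (20 mol %), PhMe (1 mM), 80 °C, slow addition
Reagents that add atoms: none
Why: The ruthenium alkylidene loads on the 2-vinylfuran terminus, forms a ruthenacyclobutane with the isopropenyl group by [2+2] cycloaddition and releases ethene on cycloreversion, so that the new C4=C5 bond closes the ten-membered carbocycle (Chauvin mechanism). The closest known reaction type is ring-closing metathesis of a monosubstituted with a 1,1-disubstituted alkene to medium-ring and macrocyclic trisubstituted cycloalkenes. One ring is closed, the ten-membered carbocycle fused to the furan, in the endo mode of metathesis macrocyclization; the olefin geometry (Z expected) is irrelevant because C4 becomes sp3 and C5=C6 is formed anew in step 15. No stereocentre is created, and C8 and C10 are remote from the reacting olefins. The step needs cyclization to outrun oligomerization and needs site selectivity among the C=C bonds: high dilution with slow addition, the cis-held 2,3-substituents of the furan and the sp2 C1 ketone (fewer transannular contacts) should favour closure, while the trisubstituted electron-poor enoate and the furan double bonds are inert to the catalyst. The free C1 ketone, both ester-type groups and the silyl ethers are tolerated, so no masking group has to be carried through the ring closure.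

Step 12
Reactants: 21 (4S,6R,10Z)-3-(TBSOCH2)-6,10-dimethyl-7-oxo-4,5,6,7,8,9-hexahydrocyclodeca[b]furan-4-yl (2E)-4-(TBDPSO)-2-methylbut-2-enoate
Product: 22 (4S,6R,10Z)-3-(hydroxymethyl)-6,10-dimethyl-7-oxo-4,5,6,7,8,9-hexahydrocyclodeca[b]furan-4-yl (2E)-4-(TBDPSO)-2-methylbut-2-enoate
Conditions: HF·pyridine, pyridine, THF, 0 °C
Reagents that add atoms: none
Why: Buffered fluoride desilylation should cleave the primary TBS ether much faster than the primary TBDPS ether, freeing the C13 hydroxyl selectively.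

Step 13
Reactants: 22 (4S,6R,10Z)-3-(hydroxymethyl)-6,10-dimethyl-7-oxo-4,5,6,7,8,9-hexahydrocyclodeca[b]furan-4-yl (2E)-4-(TBDPSO)-2-methylbut-2-enoate
Product: 23 (4S,6R,10Z)-3-(acetoxymethyl)-6,10-dimethyl-7-oxo-4,5,6,7,8,9-hexahydrocyclodeca[b]furan-4-yl (2E)-4-(TBDPSO)-2-methylbut-2-enoate
Conditions: Ac2O, pyridine, DMAP (cat.), CH2Cl2, 0 °C
Reagents that add atoms: acetic anhydride, CC(=O)OC(C)=O
Why: Acetylation of the only free hydroxyl group installs the C13 acetate before the sensitive oxidation states are raised.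

Step 14
Reactants: 23 (4S,6R,10Z)-3-(acetoxymethyl)-6,10-dimethyl-7-oxo-4,5,6,7,8,9-hexahydrocyclodeca[b]furan-4-yl (2E)-4-(TBDPSO)-2-methylbut-2-enoate
Product: 25 (4S,6R,10Z)-3-(acetoxymethyl)-11a-hydroxy-6,10-dimethyl-2,7-dioxo-2,4,5,6,7,8,9,11a-octahydrocyclodeca[b]furan-4-yl (2E)-4-(TBDPSO)-2-methylbut-2-enoate (C6 epimers), via furan endoperoxide 24 (not isolated)
Conditions: O2, visible light, 5,10,15,20-tetraphenylporphyrin (cat.), i-Pr2NEt, CH2Cl2, −78 °C
Reagents that add atoms: dioxygen, O=O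
Why: Singlet oxygen adds [4+2] to the electron-rich furan faster than to the olefins, and base-induced Kornblum–DeLaMare rearrangement of the endoperoxide removes its only α-hydrogen (at C12), placing the lactone carbonyl at C12 and the lactol hydroxyl at C6; the C6 configuration is inconsequential.

Step 15
Reactants: 25 (4S,6R,10Z)-3-(acetoxymethyl)-11a-hydroxy-6,10-dimethyl-2,7-dioxo-2,4,5,6,7,8,9,11a-octahydrocyclodeca[b]furan-4-yl (2E)-4-(TBDPSO)-2-methylbut-2-enoate
Product: 26 (1S,4R,5E,8S,10R)-13-acetoxy-1,4-epoxy-1-hydroxygermacra-5,7(11)-dien-12,6-olid-8-yl (2E)-4-(TBDPSO)-2-methylbut-2-enoate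
Conditions: (+)-10-camphorsulfonic acid (0.2 equiv), CH2Cl2, 0 °C → rt
Reagents that add atoms: none
Why: Proposed new method: acid ionizes the lactol C6–OH of the γ-hydroxybutenolide (pseudo-acid) to a C4–C5–C6 allyl cation stabilized by the ring oxygen; the transannular C1 carbonyl oxygen attacks its C4 terminus in a 5-exo sense (SN1′), and the oxocarbenium ion at C1 takes up the water just released, giving the hemiketal and the C5=C6 bond in a redox-neutral isomerization. The closest known reaction types are acid-catalysed ionization/dehydration of pseudo-acids to γ-ylidenebutenolides and transannular hemiketalization/oxa-conjugate addition in ten-membered rings. C4 and C1 are set together (the bridge forces them cis) under control of C8 and C10, whose acyloxy and methyl groups should prefer the oxygen-bridged face over the C2–C3 bridge of the bicyclo[6.2.1] skeleton; because C4–O is allylic the closure should be reversible and reflect this preference. The ring forces the E geometry (C4 cis to C7).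

Step 16
Reactants: 26 (1S,4R,5E,8S,10R)-13-acetoxy-1,4-epoxy-1-hydroxygermacra-5,7(11)-dien-12,6-olid-8-yl (2E)-4-(TBDPSO)-2-methylbut-2-enoate
Product: 27 (1S,4R,5E,8S,10R)-13-acetoxy-1,4-epoxy-1-hydroxygermacra-5,7(11)-dien-12,6-olid-8-yl (2E)-4-hydroxy-2-methylbut-2-enoate (CNP0154520.1)
Conditions: HF·pyridine (excess), THF, 0 °C → rt
Reagents that add atoms: none
Why: Fluoride-mediated cleavage of the TBDPS ether under non-basic conditions, which should spare the allylic C13 acetate, the hemiketal and the ylidene butenolide.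

**Compound list**

1 | furan-3,4-diyldimethanol | OCc1cocc1CO | starting material
2 | [4-(TBSOCH2)furan-3-yl]methanol | CC(C)(C)[Si](C)(C)OCc1cocc1CO | intermediate
3 | 4-(TBSOCH2)furan-3-carboxylic acid | CC(C)(C)[Si](C)(C)OCc1cocc1C(=O)O | intermediate
4 | lithium 2-lithio-4-(TBSOCH2)furan-3-carboxylate (dilithiated furoate) | [Li]c1occ(CO[Si](C)(C)C(C)(C)C)c1C(=O)O[Li] | intermediate
5 | lithium 2-(chlorozincio)-4-(TBSOCH2)furan-3-carboxylate (furylzinc chloride) | Cl[Zn]c1occ(CO[Si](C)(C)C(C)(C)C)c1C(=O)O[Li] | intermediate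
6 | 2-ethenyl-4-(TBSOCH2)furan-3-carboxylic acid | C=Cc1occ(CO[Si](C)(C)C(C)(C)C)c1C(=O)O | intermediate
7 | methyl (2S)-3-bromo-2-methylpropanoate | COC(=O)[C@H](C)CBr | starting material
8 | 2-ethenyl-4-(TBSOCH2)furan-3-carbonyl chloride | C=Cc1occ(CO[Si](C)(C)C(C)(C)C)c1C(Cl)=O | intermediate
9 | [(2S)-3-methoxy-2-methyl-3-oxopropyl]zinc bromide | COC(=O)[C@H](C)C[Zn]Br | intermediate
10 | methyl (2R)-4-[2-ethenyl-4-(TBSOCH2)furan-3-yl]-2-methyl-4-oxobutanoate | COC(=O)[C@H](C)CC(=O)c1c(C=C)occ1CO[Si](C)(C)C(C)(C)C | intermediate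
11 | (3R,5S)-5-[2-ethenyl-4-(TBSOCH2)furan-3-yl]-3-methyloxolan-2-one | C[C@@H]1C[C@@H](c2c(C=C)occ2CO[Si](C)(C)C(C)(C)C)OC1=O | intermediate
12 | (2R,4S)-4-[2-ethenyl-4-(TBSOCH2)furan-3-yl]-4-hydroxy-N-methoxy-N,2-dimethylbutanamide | CON(C)C(=O)[C@H](C)C[C@H](O)c1c(C=C)occ1CO[Si](C)(C)C(C)(C)C | intermediate
13 | 4-bromo-2-methylbut-1-ene | C=C(C)CCBr | starting material
14 | (3-methylbut-3-en-1-yl)magnesium bromide | C=C(C)CC[Mg]Br | intermediate
15 | (6R,8S)-8-[2-ethenyl-4-(TBSOCH2)furan-3-yl]-8-hydroxy-2,6-dimethyloct-1-en-5-one | C=C(C)CCC(=O)[C@H](C)C[C@H](O)c1c(C=C)occ1CO[Si](C)(C)C(C)(C)C | intermediate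
16 | 2-{[tert-butyl(diphenyl)silyl]oxy}acetaldehyde | O=CCO[Si](c1ccccc1)(c1ccccc1)C(C)(C)C | starting material
17 | ethyl 2-(triphenyl-λ5-phosphanylidene)propanoate | CCOC(=O)C(C)=P(c1ccccc1)(c1ccccc1)c1ccccc1 | starting material
18 | ethyl (2E)-4-(TBDPSO)-2-methylbut-2-enoate | CCOC(=O)/C(C)=C/CO[Si](c1ccccc1)(c1ccccc1)C(C)(C)C | intermediate
19 | (2E)-4-(TBDPSO)-2-methylbut-2-enoic acid | OC(=O)/C(C)=C/CO[Si](c1ccccc1)(c1ccccc1)C(C)(C)C | intermediate
20 | (1S,3R)-1-[2-ethenyl-4-(TBSOCH2)furan-3-yl]-3,7-dimethyl-4-oxooct-7-en-1-yl (2E)-4-(TBDPSO)-2-methylbut-2-enoate | C=C(C)CCC(=O)[C@H](C)C[C@H](OC(=O)/C(C)=C/CO[Si](c1ccccc1)(c1ccccc1)C(C)(C)C)c1c(C=C)occ1CO[Si](C)(C)C(C)(C)C | intermediate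
21 | (4S,6R,10Z)-3-(TBSOCH2)-6,10-dimethyl-7-oxo-4,5,6,7,8,9-hexahydrocyclodeca[b]furan-4-yl (2E)-4-(TBDPSO)-2-methylbut-2-enoate | C[C@@H]1C[C@H](OC(=O)/C(C)=C/CO[Si](c2ccccc2)(c2ccccc2)C(C)(C)C)c2c(CO[Si](C)(C)C(C)(C)C)coc2/C=C(C)\CCC1=O | intermediate
22 | (4S,6R,10Z)-3-(hydroxymethyl)-6,10-dimethyl-7-oxo-4,5,6,7,8,9-hexahydrocyclodeca[b]furan-4-yl (2E)-4-(TBDPSO)-2-methylbut-2-enoate | C[C@@H]1C[C@H](OC(=O)/C(C)=C/CO[Si](c2ccccc2)(c2ccccc2)C(C)(C)C)c2c(CO)coc2/C=C(C)\CCC1=O | intermediate
23 | (4S,6R,10Z)-3-(acetoxymethyl)-6,10-dimethyl-7-oxo-4,5,6,7,8,9-hexahydrocyclodeca[b]furan-4-yl (2E)-4-(TBDPSO)-2-methylbut-2-enoate | C[C@@H]1C[C@H](OC(=O)/C(C)=C/CO[Si](c2ccccc2)(c2ccccc2)C(C)(C)C)c2c(COC(C)=O)coc2/C=C(C)\CCC1=O | intermediate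
24 | furan endoperoxide of 23 (2,11a-epidioxy-2,11a-dihydro derivative; O–O bridge from C12 to C6) | C[C@@H]1C[C@H](OC(=O)/C(C)=C/CO[Si](c2ccccc2)(c2ccccc2)C(C)(C)C)C2=C(COC(C)=O)C3OOC2(O3)/C=C(C)\CCC1=O | intermediate
25 | (4S,6R,10Z)-3-(acetoxymethyl)-11a-hydroxy-6,10-dimethyl-2,7-dioxo-2,4,5,6,7,8,9,11a-octahydrocyclodeca[b]furan-4-yl (2E)-4-(TBDPSO)-2-methylbut-2-enoate (C6 epimers) | C[C@@H]1C[C@H](OC(=O)/C(C)=C/CO[Si](c2ccccc2)(c2ccccc2)C(C)(C)C)C2=C(COC(C)=O)C(=O)OC2(O)/C=C(C)\CCC1=O | intermediate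
26 | (1S,4R,5E,8S,10R)-13-acetoxy-1,4-epoxy-1-hydroxygermacra-5,7(11)-dien-12,6-olid-8-yl (2E)-4-(TBDPSO)-2-methylbut-2-enoate | CC(=O)OCC1=C2/C(=C\[C@@]3(C)CC[C@](O)(O3)[C@H](C)C[C@@H]2OC(=O)/C(C)=C/CO[Si](c2ccccc2)(c2ccccc2)C(C)(C)C)OC1=O | intermediate
27 | (1S,4R,5E,8S,10R)-13-acetoxy-1,4-epoxy-1-hydroxygermacra-5,7(11)-dien-12,6-olid-8-yl (2E)-4-hydroxy-2-methylbut-2-enoate (CNP0154520.1) | CC(=O)OCC1=C2/C(=C\[C@@]3(C)CC[C@](O)(O3)[C@H](C)C[C@@H]2OC(=O)/C(C)=C/CO)OC1=O | target

**Step count and risks**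

Total step count: 16. Longest linear sequence: 14 steps (steps 1–7 and 10–16); steps 8–9 make the side-chain acid.

Steps most likely to fail:

1. Step 15 (proposed new method). The ionized pseudo-acid may be diverted into Nazarov-type electrocyclization of its ring-opened divinyl-ketone tautomer or into vinylogous dehydration; attack of the C1 oxygen on C4 may show poor facial selectivity; C10 may epimerize through the C1 enol. The fallback uses known chemistry, sets out from 25 and returns at 26. Treating 25 with NaHCO3 in THF/H2O should open it to the (Z)-4-oxodienoate, in which the C1 oxygen (as hydrate or hemiketal) adds reversibly to C4 of the C4=C5–C6=O enone (hemiketalization/oxa-conjugate addition under thermodynamic control). Re-acidification should give the bridged γ-hydroxybutenolide F1, and dehydration of F1 across C5–C6 with trifluoroacetic anhydride/2,6-lutidine in CH2Cl2 (pseudo-acid to γ-ylidenebutenolide) leads to 26.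

2. Step 11 (key step). Intermolecular metathesis may outrun closure of the strained ten-membered ring, and turnover at the 1,1-disubstituted olefin may be slow. The fallback sets out from 15 and returns at 21 and uses a temporary ring. PPTS with HC(OMe)3 in MeOH should convert 15 into the cyclic methyl ketal F2, a 2-methoxyoxolane that ties C1 to the C8 oxygen; its anomers equilibrate and the one with both olefin arms cis can close. Ring-closing metathesis of F2 under the step 11 conditions then occurs within a rigid oxygen-bridged frame to give the bicyclic ketal F3. PPTS in acetone/H2O should unveil the macrocyclic hydroxy ketone F4, which is esterified with 19 as in step 10 to give 21.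

3. Step 14. Singlet oxygen may also engage the C4=C5 olefin (ene reaction or [4+2] addition across the alkenylfuran), and over-oxidation is possible. The fallback sets out from 23 and returns at 25. Oxidative furan opening with NBS and NaHCO3 in acetone/H2O at −20 °C should give the (Z)-keto-enal F5. Pinnick oxidation of its aldehyde (NaClO2, NaH2PO4, 2-methylbut-2-ene, t-BuOH/H2O) gives the (Z)-4-oxo-2-enoic acid, which closes to 25.

Further compounds
F1 | step 15 | 5,6-dihydro-6-hydroxy derivative of 26 (bridged γ-hydroxybutenolide: C1–O–C4 hemiketal in place, C5H2, lactol OH at C6) | CC(=O)OCC1=C2C(O)(C[C@@]3(C)CC[C@](O)(O3)[C@H](C)C[C@@H]2OC(=O)/C(C)=C/CO[Si](c2ccccc2)(c2ccccc2)C(C)(C)C)OC1=O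
F2 | step 11 | (3R,5S)-5-[2-ethenyl-4-(TBSOCH2)furan-3-yl]-2-methoxy-3-methyl-2-(3-methylbut-3-en-1-yl)oxolane (anomers at C1) | C=C(C)CCC1(OC)O[C@H](c2c(C=C)occ2CO[Si](C)(C)C(C)(C)C)C[C@H]1C
F3 | step 11 | oxygen-bridged ring-closed ketal (C1–O–C8 bridge across the ten-membered furan-fused ring, C1 methoxy, C4=C5 Z) | C[C@@H]1C[C@@H]2OC1(OC)CC/C(C)=C\c1occ(CO[Si](C)(C)C(C)(C)C)c12
F4 | step 11 | (4S,6R,10Z)-4-hydroxy-3-(TBSOCH2)-6,10-dimethyl-5,6,8,9-tetrahydrocyclodeca[b]furan-7(4H)-one | C[C@@H]1C[C@H](O)c2c(CO[Si](C)(C)C(C)(C)C)coc2/C=C(C)\CCC1=O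
F5 | step 14 | (Z)-keto-enal from furan opening of 23 (C6 ketone and C12 aldehyde cis on the C7=C11 bond, ten-membered ring retained) | C[C@@H]1C[C@H](OC(=O)/C(C)=C/CO[Si](c2ccccc2)(c2ccccc2)C(C)(C)C)/C(C(=O)/C=C(C)\CCC1=O)=C(\COC(C)=O)C=O
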